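**Plan**
Retrosynthesis: first the 18 O–benzyl and 2 aryl C–Br bonds, then the C4–C6 interflavan bond (middle unit to catechin unit), then the C4–C8 interflavan bond between the two epicatechin gallate units, and last, in the galloylated extension unit, the O1–C2 and C3–C4 bonds of ring C.
Enabling feature: in each extension unit O1 sits on the phloroglucinol ring A ortho to C4, so O1–C8a–C4a–C4 is the heterodiene of an ortho-quinone methide and C2–C3, with B-ring aryl and gallate cis, is a (Z)-enol gallate; the later interflavan bond at C4 is carried as a methoxy group taken from the aldehyde oxidation level.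
Forward: aryl alkyne + gallic acid give the (Z)-enol gallate; its [4+2] with a salicylaldehyde acetal builds ring C with the gallate in place. This one adduct serves twice, as 4-arylthio nucleophile (middle unit) and as 8-bromo-4-methoxy electrophile (top unit). Top + middle are joined (4→8), then the dimer + 8-bromocatechin (4→6), then hydrogenolysis.
Stereochemistry: C2/C3 of both extension units come from the Z alkene geometry (cis) and a chiral phosphoric acid (absolute, relayed through the C4–OMe centre); both interflavan C4 centres come from attack anti to the neighbouring 3-gallate (4β); the catechin unit comes from (+)-catechin.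

Key step: step 4

Assumption: the sense of induction of the BINOL phosphoric acid in step 4 cannot be derived with certainty, so the acid is defined as the enantiomer that gives (2R,3R,4R)-8; 2,4-bis(benzyloxy)-6-hydroxybenzaldehyde is taken as a catalogue compound.

**Route**

Step 1
Reactants: 1 3,4-bis(benzyloxy)benzaldehyde
Product: 2 1,2-bis(benzyloxy)-4-ethynylbenzene
Conditions: dimethyl (1-diazo-2-oxopropyl)phosphonate (1.2 equiv), K2CO3 (2 equiv), MeOH, rt
Reagents that add atoms: dimethyl (1-diazo-2-oxopropyl)phosphonate, COP(=O)(OC)C(=[N+]=[N-])C(C)=O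
Why: Seyferth–Gilbert homologation in its Ohira–Bestmann form, in which methanolysis of the reagent gives the diazomethylphosphonate anion, this olefinates the aldehyde, and the diazoalkene loses N2 and rearranges to the terminal alkyne without touching the benzyl ethers; no stereocentre is formed.

Step 2
Reactants: 2 1,2-bis(benzyloxy)-4-ethynylbenzene; 3 3,4,5-tris(benzyloxy)benzoic acid
Product: 4 (Z)-2-[3,4-bis(benzyloxy)phenyl]ethenyl 3,4,5-tris(benzyloxy)benzoate
Conditions: [RuCl2(p-cymene)]2 (1 mol %), P(4-ClC6H4)3 (3 mol %), DMAP (4 mol %), toluene, 60 °C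
Reagents that add atoms: none
Why: ruthenium-catalysed anti-Markovnikov addition of a carboxylic acid to a terminal alkyne, in which the carboxylate attacks the α-carbon of a ruthenium vinylidene and protonation of the alkenyl complex should deliver the (Z)-enol ester, so the cis geometry that later becomes the 2,3-cis relationship is set here by the mechanism.

Step 3
Reactants: 5 2,4-bis(benzyloxy)-6-hydroxybenzaldehyde
Product: 6 3,5-bis(benzyloxy)-2-(dimethoxymethyl)phenol
Conditions: HC(OMe)3 (5 equiv), MeOH, PPTS (5 mol %), rt; Et3N quench; used crude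
Reagents that add atoms: methanol, CO; trimethyl orthoformate, COC(OC)OC
Why: acid-catalysed acetalisation driven by the orthoformate as water scavenger turns the aldehyde into an ionisable acetal while the ortho phenol stays free; no stereocentre is formed.

Step 4
Reactants: 6 3,5-bis(benzyloxy)-2-(dimethoxymethyl)phenol; 4 (Z)-2-[3,4-bis(benzyloxy)phenyl]ethenyl 3,4,5-tris(benzyloxy)benzoate
Product: 8 (2R,3R,4R)-5,7-bis(benzyloxy)-2-[3,4-bis(benzyloxy)phenyl]-4-methoxychroman-3-yl 3,4,5-tris(benzyloxy)benzoate (all-cis; 4α-methoxy perbenzyl epicatechin gallate), via 4-methoxy o-quinone methide 7 (not isolated)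
Conditions: TRIP (10 mol %, enantiomer as required for 8), 5 Å MS, toluene, −20 °C; 6 added slowly to 4 (1.5 equiv)
Reagents that add atoms: none
Why: Proposed new method: the phosphoric acid ionises acetal 6 with loss of methanol to the (E)-4-methoxy o-quinone methide 7 (its O-protonated form is the 2-hydroxyaryl oxocarbenium ion), held as a contact ion pair in which the phosphate hydrogen-bonds the ring A oxygen, and 7 undergoes an inverse-electron-demand oxa-[4+2] cycloaddition with the Z-enol gallate 4 in which the gallate-bearing alkene carbon bonds to C4 and the ring A oxygen bonds to C2. The closest known reaction types are the chiral phosphoric acid catalysed [4+2] cycloaddition of in situ generated o-quinone methides with styrenes and enol ethers and the acid-mediated chroman synthesis from salicylaldehyde acetals and alkenes; new are the enol ester as dienophile and the acetal-derived 4-alkoxy quinone methide in an asymmetric setting. Ring C closes by a suprafacial [4π+2π] cycloaddition that should be concerted but asynchronous, C3–C4 leading and O1–C2 lagging (in the stepwise limit the O1–C2 bond is a 6-exo-trig capture of the benzylic cation by the phosphate-bound phenolic oxygen). C4 is set by the catalyst, whose 2,4,6-triisopropylphenyl wall shields one face of the methide carbon; C2 and C3 are set relative to each other by the Z geometry of 4 (suprafacial addition gives 2,3-cis) and relative to C4 by the endo orientation of the B-ring aryl under the quinone methide, so C4 is a relay centre that is erased when it ionises in steps 5 and 7. The step needs O1-to-C2 regioselectivity (secured by the 3,4-dibenzyloxyphenyl group, a far better cation stabiliser than the acyloxy group), retention of the cis relationship (secured by immediate collapse inside the ion pair in toluene at low temperature, before C2–C3 rotation or gallate participation) and endo selectivity (any exo isomer, which would carry the mirror-image C2/C3 pair once C4 is erased, is removed by chromatography at this stage).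

Step 5
Reactants: 8 all-cis 4α-methoxy perbenzyl epicatechin gallate (first portion)
Product: 9 (2R,3S,4S)-5,7-bis(benzyloxy)-2-[3,4-bis(benzyloxy)phenyl]-4-[(2,6-dimethylphenyl)sulfanyl]chroman-3-yl 3,4,5-tris(benzyloxy)benzoate (2,3-cis, 3,4-trans; 4β-arylthio)
Conditions: 2,6-Me2C6H3SH (5 equiv), TMSOTf (0.1 equiv), CH2Cl2, −78 to −40 °C; Et3N quench
Reagents that add atoms: 2,6-dimethylbenzenethiol, Cc1cccc(C)c1S
Why: Lewis-acid-mediated SN1 exchange at C4 (the benzylic cation is stabilised by ring A and bridged on its α-face by the 3-gallate carbonyl), in which the thiol, a far better nucleophile than any arene C–H present, attacks anti to the gallate to give the 4β-sulfide, a soft leaving group that is inert to the hard activator of step 7.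

Step 6
Reactants: 8 all-cis 4α-methoxy perbenzyl epicatechin gallate (second portion)
Product: 10 (2R,3R,4R)-8-bromo-5,7-bis(benzyloxy)-2-[3,4-bis(benzyloxy)phenyl]-4-methoxychroman-3-yl 3,4,5-tris(benzyloxy)benzoate
Conditions: NBS (1.0 equiv), CH2Cl2, −78 to 0 °C
Reagents that add atoms: N-bromosuccinimide, O=C1CCC(=O)N1Br
Why: electrophilic aromatic bromination takes place at C8, the most nucleophilic position of the 5,7-dialkoxylated ring A as is usual for benzylated flavan-3-ols, and the bromine then blocks self-condensation of the electrophilic top unit; no stereocentre is affected.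

Step 7
Reactants: 10 8-bromo-4α-methoxy top unit; 9 4β-arylthio middle unit (1.5 equiv)
Product: 11 perbenzylated dimer 8-bromo-epicatechin 3-O-gallate-(4β→8)-4β-[(2,6-dimethylphenyl)sulfanyl]epicatechin 3-O-gallate (fourteen O-benzyl groups)
Conditions: TMSOTf (0.2 equiv), 4 Å MS, CH2Cl2, −78 °C; Et3N quench
Reagents that add atoms: none
Why: Lewis-acid-promoted Friedel–Crafts alkylation of a flavan C8 by a flavan-4-yl cation, in which TMSOTf ionises only the 4-methoxy group of 10, the cation cannot self-condense because its own C8 is brominated, and C8 of 9 attacks the face anti to the participating 3-gallate so that the new C4 centre should be 4β (3,4-trans), while the arylthio group of 9 is left alone by the hard activator.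

Step 8
Reactants: 12 (+)-catechin, (2R,3S)
Product: 13 5,7,3',4'-tetra-O-benzyl-(+)-catechin
Conditions: BnBr (4.4 equiv), K2CO3, DMF, 0 °C to rt
Reagents that add atoms: benzyl bromide, BrCc1ccccc1
Why: Williamson etherification with K2CO3 deprotonates only the four phenols, so the aliphatic 3-OH stays free and both stereocentres of (+)-catechin are carried through unchanged.

Step 9
Reactants: 13 5,7,3',4'-tetra-O-benzyl-(+)-catechin
Product: 14 8-bromo-5,7,3',4'-tetra-O-benzyl-(+)-catechin
Conditions: NBS (1.0 equiv), CH2Cl2, −78 °C to rt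
Reagents that add atoms: N-bromosuccinimide, O=C1CCC(=O)N1Br
Why: electrophilic bromination with NBS at C8 of ring A blocks this position so that the next C–C bond is forced to C6; the stereocentres are untouched.

Step 10
Reactants: 11 perbenzylated 4'β-arylthio dimer; 14 8-bromo-5,7,3',4'-tetra-O-benzyl-(+)-catechin (3 equiv)
Product: 15 perbenzylated dibromo trimer 8-bromo-epicatechin 3-O-gallate-(4β→8)-epicatechin 3-O-gallate-(4β→6)-8-bromocatechin (eighteen O-benzyl groups, 3-OH of the catechin unit free)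
Conditions: AgBF4 (2.5 equiv), THF, 0 °C, dark
Reagents that add atoms: none
Why: thiophilic activation of the 4-arylthio group by the silver salt gives the C4 cation of the middle unit, which undergoes Friedel–Crafts alkylation at C6 of 14 (the only free position of its ring A, C8 being brominated) from the face anti to the 3-gallate so that the new C4 centre should be 4β, while the capped top unit cannot compete through C8 and 14 is in excess.

Step 11
Reactants: 15 perbenzylated dibromo trimer
Product: 16 epicatechin 3-O-gallate-(4β→8)-epicatechin 3-O-gallate-(4β→6)-catechin (CNP0154615.1)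
Conditions: H2 (1 atm), Pd(OH)2/C, THF–MeOH–H2O, rt; filtration under argon, lyophilisation
Reagents that add atoms: none
Why: palladium-catalysed hydrogenolysis cleaves all eighteen benzyl ethers and both aryl C–Br bonds in one operation while the gallate esters, the pyran C–O bonds and the interflavan bonds survive, so no stereocentre is touched.

**Compound list**
1 | 3,4-bis(benzyloxy)benzaldehyde | O=Cc1ccc(OCc2ccccc2)c(OCc2ccccc2)c1 | starting material
2 | 1,2-bis(benzyloxy)-4-ethynylbenzene | C#Cc1ccc(OCc2ccccc2)c(OCc2ccccc2)c1 | intermediate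
3 | 3,4,5-tris(benzyloxy)benzoic acid | OC(=O)c1cc(OCc2ccccc2)c(OCc2ccccc2)c(OCc2ccccc2)c1 | starting material
4 | (Z)-2-[3,4-bis(benzyloxy)phenyl]ethenyl 3,4,5-tris(benzyloxy)benzoate | O=C(O/C=C\c1ccc(OCc2ccccc2)c(OCc2ccccc2)c1)c1cc(OCc2ccccc2)c(OCc2ccccc2)c(OCc2ccccc2)c1 | intermediate
5 | 2,4-bis(benzyloxy)-6-hydroxybenzaldehyde | O=Cc1c(O)cc(OCc2ccccc2)cc1OCc1ccccc1 | starting material
6 | 3,5-bis(benzyloxy)-2-(dimethoxymethyl)phenol | COC(OC)c1c(O)cc(OCc2ccccc2)cc1OCc1ccccc1 | intermediate
7 | (6E)-3,5-bis(benzyloxy)-6-(methoxymethylidene)cyclohexa-2,4-dien-1-one | CO/C=C1/C(=O)C=C(OCc2ccccc2)C=C1OCc1ccccc1 | intermediate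
8 | (2R,3R,4R)-5,7-bis(benzyloxy)-2-[3,4-bis(benzyloxy)phenyl]-4-methoxychroman-3-yl 3,4,5-tris(benzyloxy)benzoate (all-cis) | O=C(O[C@@H]1[C@H](OC)c2c(OCc3ccccc3)cc(OCc3ccccc3)cc2O[C@@H]1c1ccc(OCc2ccccc2)c(OCc2ccccc2)c1)c1cc(OCc2ccccc2)c(OCc2ccccc2)c(OCc2ccccc2)c1 | intermediate
9 | (2R,3S,4S)-5,7-bis(benzyloxy)-2-[3,4-bis(benzyloxy)phenyl]-4-[(2,6-dimethylphenyl)sulfanyl]chroman-3-yl 3,4,5-tris(benzyloxy)benzoate (2,3-cis, 3,4-trans) | O=C(O[C@@H]1[C@@H](Sc2c(C)cccc2C)c2c(OCc3ccccc3)cc(OCc3ccccc3)cc2O[C@@H]1c1ccc(OCc2ccccc2)c(OCc2ccccc2)c1)c1cc(OCc2ccccc2)c(OCc2ccccc2)c(OCc2ccccc2)c1 | intermediate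
10 | (2R,3R,4R)-8-bromo-5,7-bis(benzyloxy)-2-[3,4-bis(benzyloxy)phenyl]-4-methoxychroman-3-yl 3,4,5-tris(benzyloxy)benzoate (all-cis) | O=C(O[C@@H]1[C@H](OC)c2c(OCc3ccccc3)cc(OCc3ccccc3)c(Br)c2O[C@@H]1c1ccc(OCc2ccccc2)c(OCc2ccccc2)c1)c1cc(OCc2ccccc2)c(OCc2ccccc2)c(OCc2ccccc2)c1 | intermediate
11 | perbenzylated 8-bromo-epicatechin 3-O-gallate-(4β→8)-4β-[(2,6-dimethylphenyl)sulfanyl]epicatechin 3-O-gallate | O=C(O[C@@H]1[C@@H](c2c(OCc3ccccc3)cc(OCc3ccccc3)c3c2O[C@H](c2ccc(OCc4ccccc4)c(OCc4ccccc4)c2)[C@H](OC(=O)c2cc(OCc4ccccc4)c(OCc4ccccc4)c(OCc4ccccc4)c2)[C@H]3Sc2c(C)cccc2C)c2c(OCc3ccccc3)cc(OCc3ccccc3)c(Br)c2O[C@@H]1c1ccc(OCc2ccccc2)c(OCc2ccccc2)c1)c1cc(OCc2ccccc2)c(OCc2ccccc2)c(OCc2ccccc2)c1 | intermediate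
12 | (+)-catechin, (2R,3S) | O[C@H]1Cc2c(O)cc(O)cc2O[C@@H]1c1ccc(O)c(O)c1 | starting material
13 | 5,7,3',4'-tetra-O-benzyl-(+)-catechin | O[C@H]1Cc2c(OCc3ccccc3)cc(OCc3ccccc3)cc2O[C@@H]1c1ccc(OCc2ccccc2)c(OCc2ccccc2)c1 | intermediate
14 | 8-bromo-5,7,3',4'-tetra-O-benzyl-(+)-catechin | O[C@H]1Cc2c(OCc3ccccc3)cc(OCc3ccccc3)c(Br)c2O[C@@H]1c1ccc(OCc2ccccc2)c(OCc2ccccc2)c1 | intermediate
15 | perbenzylated 8-bromo-epicatechin 3-O-gallate-(4β→8)-epicatechin 3-O-gallate-(4β→6)-8-bromocatechin | O=C(O[C@@H]1[C@@H](c2c(OCc3ccccc3)cc(OCc3ccccc3)c3c2O[C@H](c2ccc(OCc4ccccc4)c(OCc4ccccc4)c2)[C@H](OC(=O)c2cc(OCc4ccccc4)c(OCc4ccccc4)c(OCc4ccccc4)c2)[C@H]3c2c(OCc4ccccc4)c(Br)c3c(c2OCc4ccccc4)C[C@H](O)[C@@H](c2ccc(OCc4ccccc4)c(OCc4ccccc4)c2)O3)c2c(OCc3ccccc3)cc(OCc3ccccc3)c(Br)c2O[C@@H]1c1ccc(OCc2ccccc2)c(OCc2ccccc2)c1)c1cc(OCc2ccccc2)c(OCc2ccccc2)c(OCc2ccccc2)c1 | intermediate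
16 | epicatechin 3-O-gallate-(4β→8)-epicatechin 3-O-gallate-(4β→6)-catechin | O=C(O[C@@H]1[C@@H](c2c(O)cc(O)c3c2O[C@H](c2ccc(O)c(O)c2)[C@H](OC(=O)c2cc(O)c(O)c(O)c2)[C@H]3c2c(O)cc3c(c2O)C[C@H](O)[C@@H](c2ccc(O)c(O)c2)O3)c2c(O)cc(O)cc2O[C@@H]1c1ccc(O)c(O)c1)c1cc(O)c(O)c(O)c1 | target

**Summary**
Total steps: 11. Longest linear sequence: 7 steps (1, 2, 4, 6, 7, 10, 11).

Steps most likely to fail:

1. Step 4 (Proposed new method). The cycloaddition may leave the concerted path: C2–C3 rotation or gallate participation in a benzylic cation would erode the cis relationship, the catalyst may discriminate the faces poorly, and self-condensation of the electron-rich acetal may outrun a sluggish enol ester. The fallback uses known chemistry and sets out from 13 and 3. Oxidation of 13 with Dess–Martin periodinane should give (2R)-5,7-bis(benzyloxy)-2-[3,4-bis(benzyloxy)phenyl]chroman-3-one F1. Reduction with LiBH(sec-Bu)3 at −78 °C, hydride entering anti to the C2 aryl, should give 5,7,3',4'-tetra-O-benzyl-(−)-epicatechin F2. Benzylic oxidation with DDQ in the presence of methanol should give 4β-methoxy-5,7,3',4'-tetra-O-benzylepicatechin F3. Esterification with 3 (DCC, DMAP) should give the 4β-methoxy epimer of 8, 4β-methoxy perbenzyl epicatechin gallate F4. Because C4 is ionised in the next operations, F4 enters step 5 unchanged and returns to the route at 9. Bromination of F4 with NBS gives its 8-bromo derivative F5, which under the conditions of step 7 with 9 returns to the route at 11.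

2. Step 10. Attack by the hindered, bromine-deactivated C6 position may be slow, so that the C4 cation of the dimer is consumed by self-oligomerisation or by acid-induced scrambling of the existing interflavan bond. The fallback changes the order of assembly and sets out from 8 and 14. Slow addition of 8 to 14 (5 equiv) and TMSOTf in CH2Cl2 at −78 °C, so that its cation always meets a large excess of the C8-blocked catechin, should give the perbenzylated epicatechin 3-O-gallate-(4β→6)-8-bromocatechin dimer F6, whose only free nucleophilic ring is ring A of the gallate unit. Alkylation of F6 at C8 of that unit by the capped electrophile 10 (TMSOTf, −78 °C) returns to the route at 15.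

3. Step 7. Orthogonality may be lost through premature activation or intermolecular transfer of the arylthio group, and attack through C6 of 9 may compete. The fallback reverses the order of the two activation modes and sets out from 10. Thio-exchange of 10 (2,6-dimethylbenzenethiol, TMSOTf) should give the 8-bromo-4β-[(2,6-dimethylphenyl)sulfanyl] perbenzyl epicatechin gallate F7. Its activation with AgBF4, buffered with 2,6-di-tert-butyl-4-methylpyridine, in the presence of 8 as nucleophile should give the perbenzylated 8-bromo-epicatechin 3-O-gallate-(4β→8)-4α-methoxyepicatechin 3-O-gallate dimer F8. Hard activation of F8 with TMSOTf in the presence of 14 returns to the route at 15.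

**Further compounds**
F1 | step 4 | (2R)-5,7-bis(benzyloxy)-2-[3,4-bis(benzyloxy)phenyl]chroman-3-one | O=C1Cc2c(OCc3ccccc3)cc(OCc3ccccc3)cc2O[C@@H]1c1ccc(OCc2ccccc2)c(OCc2ccccc2)c1
F2 | step 4 | 5,7,3',4'-tetra-O-benzyl-(−)-epicatechin | O[C@@H]1Cc2c(OCc3ccccc3)cc(OCc3ccccc3)cc2O[C@@H]1c1ccc(OCc2ccccc2)c(OCc2ccccc2)c1
F3 | step 4 | 4β-methoxy-5,7,3',4'-tetra-O-benzylepicatechin, (2R,3R,4S) | O[C@@H]1[C@@H](OC)c2c(OCc3ccccc3)cc(OCc3ccccc3)cc2O[C@@H]1c1ccc(OCc2ccccc2)c(OCc2ccccc2)c1
F4 | step 4 | 4β-methoxy perbenzyl epicatechin gallate (C4 epimer of 8) | O=C(O[C@@H]1[C@@H](OC)c2c(OCc3ccccc3)cc(OCc3ccccc3)cc2O[C@@H]1c1ccc(OCc2ccccc2)c(OCc2ccccc2)c1)c1cc(OCc2ccccc2)c(OCc2ccccc2)c(OCc2ccccc2)c1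
F5 | step 4 | 8-bromo-4β-methoxy perbenzyl epicatechin gallate (C4 epimer of 10) | O=C(O[C@@H]1[C@@H](OC)c2c(OCc3ccccc3)cc(OCc3ccccc3)c(Br)c2O[C@@H]1c1ccc(OCc2ccccc2)c(OCc2ccccc2)c1)c1cc(OCc2ccccc2)c(OCc2ccccc2)c(OCc2ccccc2)c1
F6 | step 10 | perbenzylated epicatechin 3-O-gallate-(4β→6)-8-bromocatechin | O=C(O[C@@H]1[C@@H](c2c(OCc3ccccc3)c(Br)c3c(c2OCc2ccccc2)C[C@H](O)[C@@H](c2ccc(OCc4ccccc4)c(OCc4ccccc4)c2)O3)c2c(OCc3ccccc3)cc(OCc3ccccc3)cc2O[C@@H]1c1ccc(OCc2ccccc2)c(OCc2ccccc2)c1)c1cc(OCc2ccccc2)c(OCc2ccccc2)c(OCc2ccccc2)c1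
F7 | step 7 | 8-bromo-4β-[(2,6-dimethylphenyl)sulfanyl] perbenzyl epicatechin gallate | O=C(O[C@@H]1[C@@H](Sc2c(C)cccc2C)c2c(OCc3ccccc3)cc(OCc3ccccc3)c(Br)c2O[C@@H]1c1ccc(OCc2ccccc2)c(OCc2ccccc2)c1)c1cc(OCc2ccccc2)c(OCc2ccccc2)c(OCc2ccccc2)c1
F8 | step 7 | perbenzylated 8-bromo-epicatechin 3-O-gallate-(4β→8)-4α-methoxyepicatechin 3-O-gallate | O=C(O[C@@H]1[C@@H](c2c(OCc3ccccc3)cc(OCc3ccccc3)c3c2O[C@H](c2ccc(OCc4ccccc4)c(OCc4ccccc4)c2)[C@H](OC(=O)c2cc(OCc4ccccc4)c(OCc4ccccc4)c(OCc4ccccc4)c2)[C@@H]3OC)c2c(OCc3ccccc3)cc(OCc3ccccc3)c(Br)c2O[C@@H]1c1ccc(OCc2ccccc2)c(OCc2ccccc2)c1)c1cc(OCc2ccccc2)c(OCc2ccccc2)c(OCc2ccccc2)c1
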